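**Retrosynthetic overview**
- Kanzonol I comes from its 4'-O-TBS ether. The last step only frees the phenol.
- Rings C and D are disconnected together. Cutting C4–C4a (Friedel–Crafts) is tied to a 1,2-shift of ring B from C3 back to the neighbouring CH2, and C3'–C4'' is cut as an alkyne hydroarylation. This gives an acyclic (R)-1-aryl-3-aryloxypropan-2-ol that carries a 1,1-dimethylpropargyl ether.
- The ring B–CH2 bond is cut to a ring B aryl Grignard reagent and the (R)-glycidyl ether of the ring A phenol. The only stereocentre comes from the glycidyl unit and is inverted once, in the key step.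
- The ring A phenol comes from 1,3-dimethoxybenzene (lithiation/prenylation, then C–H borylation/oxidation). The ring B bromide comes from 4-bromoresorcinol (silylation, propargylation).
- Ring order: A and B are bought as benzene rings. C and then D close in one flask operation.

Assumption: the stereocentre of the given SMILES is read as (3R). Isoflavan numbering is used, with A = dimethoxy-prenyl benzene ring, C = dihydropyran, B = resorcinol-derived ring and D = dimethylpyran.

**Step 1**
Reactants: 1 1,3-dimethoxybenzene; 2 prenyl bromide (1-bromo-3-methylbut-2-ene)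
Product: 4 1,3-dimethoxy-2-(3-methylbut-2-en-1-yl)benzene, via 2,6-dimethoxyphenyllithium 3 (not isolated)
Conditions: n-BuLi, THF, 0 °C to rt; then 2, −78 °C to rt
Reagents that add atoms: n-butyllithium, [Li]CCCC (lithium of 3 only; no atom of it stays in 4)
Why: Directed ortho-lithiation takes the C–H between the two chelating methoxy groups, and aryllithium 3 then displaces the primary allylic bromide of 2 in an SN2 alkylation.

**Step 2**
Reactants: 4 1,3-dimethoxy-2-(3-methylbut-2-en-1-yl)benzene
Product: 6 3,5-dimethoxy-4-(3-methylbut-2-en-1-yl)phenol, via aryl pinacol boronate 5 (not isolated)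
Conditions: [Ir(OMe)(cod)]2 (1 mol %), 4,4'-di-tert-butyl-2,2'-bipyridine (2 mol %), B2pin2, THF, 80 °C (sealed); then 30% H2O2, NaOH, THF–H2O, 0 °C; 1 M HCl to pH 6
Reagents that add atoms: bis(pinacolato)diboron, CC1(C)OB(OC1(C)C)B1OC(C)(C)C(C)(C)O1 (Bpin of 5 only); hydrogen peroxide, OO (the phenol oxygen of 6)
Why: Sterically controlled iridium-catalysed aromatic C–H borylation takes the only ring C–H without an ortho substituent (para to the prenyl group) and leaves the trisubstituted alkene alone, and basic peroxide then turns C–B into C–O by a boron-to-oxygen 1,2-aryl shift.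

**Step 3**
Reactants: 6 3,5-dimethoxy-4-(3-methylbut-2-en-1-yl)phenol; 7 (R)-glycidyl 3-nitrobenzenesulfonate
Product: 8 (R)-2-{[3,5-dimethoxy-4-(3-methylbut-2-en-1-yl)phenoxy]methyl}oxirane
Conditions: K2CO3, DMF, rt to 40 °C
Reagents that add atoms: none
Why: In this Williamson ether synthesis the phenoxide displaces the primary nosylate faster than it opens the epoxide, and no bond to the stereocentre is touched, so the (R) configuration of 7 is carried into 8.

**Step 4**
Reactants: 9 4-bromoresorcinol
Product: 10 2-bromo-5-(tert-butyldimethylsilyloxy)phenol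
Conditions: TBSCl (1.0 equiv), imidazole, CH2Cl2, 0 °C
Reagents that add atoms: tert-butyldimethylsilyl chloride, CC(C)(C)[Si](C)(C)Cl
Why: Kinetic monosilylation takes the unhindered hydroxyl para to bromine, because the hydroxyl ortho to bromine is shielded and hydrogen-bonded to the halogen.

**Step 5**
Reactants: 10 2-bromo-5-(tert-butyldimethylsilyloxy)phenol; 11 3-chloro-3-methylbut-1-yne
Product: 12 1-bromo-4-(tert-butyldimethylsilyloxy)-2-(2-methylbut-3-yn-2-yloxy)benzene
Conditions: DBU, CuCl2 (1 mol %), MeCN, 0 °C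
Reagents that add atoms: none
Why: Copper-catalysed propargylic etherification (copper-assisted ionisation of the tertiary propargylic chloride, then O-attack) alkylates the only free OH under conditions that keep the aryl silyl ether.

**Step 6**
Reactants: 12 1-bromo-4-(tert-butyldimethylsilyloxy)-2-(2-methylbut-3-yn-2-yloxy)benzene; 8 (R)-2-{[3,5-dimethoxy-4-(3-methylbut-2-en-1-yl)phenoxy]methyl}oxirane
Product: 15 (R)-1-[4-(tert-butyldimethylsilyloxy)-2-(2-methylbut-3-yn-2-yloxy)phenyl]-3-[3,5-dimethoxy-4-(3-methylbut-2-en-1-yl)phenoxy]propan-2-ol, via alkynylmagnesium bromide 13 (not isolated), via bis-Grignard reagent 14 (not isolated)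
Conditions: EtMgBr (1.05 equiv), THF, 0 °C to rt; Mg, LiCl, THF, rt to 40 °C; then CuI (10 mol %), 8, −30 to 0 °C; aq NH4Cl
Reagents that add atoms: ethylmagnesium bromide, CC[Mg]Br (MgBr of 13 and 14 only); magnesium, [Mg] (aryl–Mg of 14 only)
Why: Copper-catalysed SN2 opening of a terminal epoxide by an aryl Grignard reagent occurs at the CH2 terminus; the alkyne is masked as its magnesium acetylide, which does not open epoxides at this temperature and is a non-transferable ligand on copper, and the stereocentre is not involved, so (R) is kept.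

**Step 7**
Reactants: 15 (R)-1-[4-(tert-butyldimethylsilyloxy)-2-(2-methylbut-3-yn-2-yloxy)phenyl]-3-[3,5-dimethoxy-4-(3-methylbut-2-en-1-yl)phenoxy]propan-2-ol
Product: 19 (R)-tert-butyl({8-[5,7-dimethoxy-6-(3-methylbut-2-en-1-yl)chroman-3-yl]-2,2-dimethyl-2H-chromen-5-yl}oxy)dimethylsilane, via secondary triflate 16 (not isolated), via phenonium ion 17 (not isolated), via ring-C-closed propargyl ether 18 (not isolated)
Conditions: Tf2O (1.1 equiv), 2,6-di-tert-butyl-4-methylpyridine (3 equiv), Ph3PAuNTf2 (5 mol %), CH2Cl2 (0.01 M), −78 °C to rt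
Reagents that add atoms: trifluoromethanesulfonic anhydride, O=S(=O)(OS(=O)(=O)C(F)(F)F)C(F)(F)F (CF3SO2 group of 16 and counter-ion of 17 only; nothing of it stays in 19)
Why: Proposed new method: O-triflation gives 16, whose 2,4-dioxygenated ring B displaces triflate from the back side (Ar1-3 neighbouring-group participation, one clean inversion that fixes C3 as R) to give phenonium ion 17; ring A, a phloroglucinol triether with two equivalent ortho positions, opens the cyclopropane at its CH2 carbon in a six-ring Friedel–Crafts closure, so ring B ends on C3 (net 1,2-aryl shift, C3–aryl bond never broken) and ring C is formed as 18; on warming, the monovalent gold catalyst closes ring D by 6-endo-dig hydroarylation at C3', the only free position ortho to the propargyl ether; the closest known reaction types are aryl-assisted solvolysis with Friedel–Crafts capture of phenonium ions, the 6-endo epoxide–arene cyclisation of aryl glycidyl ethers to chroman-3-ols (same geometry, with oxygen in place of the spiro carbon), and the gold-catalysed cycloisomerisation of aryl 1,1-dimethylpropargyl ethers to 2,2-dimethyl-2H-chromenes.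

**Step 8**
Reactants: 19 (R)-tert-butyl({8-[5,7-dimethoxy-6-(3-methylbut-2-en-1-yl)chroman-3-yl]-2,2-dimethyl-2H-chromen-5-yl}oxy)dimethylsilane
Product: 20 Kanzonol I [(R)-8-[5,7-dimethoxy-6-(3-methylbut-2-en-1-yl)chroman-3-yl]-2,2-dimethyl-2H-chromen-5-ol]
Conditions: TBAF, AcOH (1:1), THF, 0 °C
Reagents that add atoms: none
Why: Fluoride-driven cleavage of the aryl silyl ether (strong Si–F bond) is buffered with acetic acid, so the phenol, both alkenes and the non-acidic C3 stereocentre are left untouched.

**Compound list**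
1 | 1,3-dimethoxybenzene | COc1cccc(OC)c1 | starting material
2 | prenyl bromide (1-bromo-3-methylbut-2-ene) | CC(C)=CCBr | starting material
3 | 2,6-dimethoxyphenyllithium | COc1cccc(OC)c1[Li] | intermediate
4 | 1,3-dimethoxy-2-(3-methylbut-2-en-1-yl)benzene | COc1cccc(OC)c1CC=C(C)C | intermediate
5 | 2-[3,5-dimethoxy-4-(3-methylbut-2-en-1-yl)phenyl]-4,4,5,5-tetramethyl-1,3,2-dioxaborolane | COc1cc(B2OC(C)(C)C(C)(C)O2)cc(OC)c1CC=C(C)C | intermediate
6 | 3,5-dimethoxy-4-(3-methylbut-2-en-1-yl)phenol | COc1cc(O)cc(OC)c1CC=C(C)C | intermediate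
7 | (R)-glycidyl 3-nitrobenzenesulfonate | O=S(=O)(OC[C@H]1CO1)c1cccc([N+](=O)[O-])c1 | starting material
8 | (R)-2-{[3,5-dimethoxy-4-(3-methylbut-2-en-1-yl)phenoxy]methyl}oxirane | COc1cc(OC[C@H]2CO2)cc(OC)c1CC=C(C)C | intermediate
9 | 4-bromoresorcinol | Oc1ccc(Br)c(O)c1 | starting material
10 | 2-bromo-5-(tert-butyldimethylsilyloxy)phenol | CC(C)(C)[Si](C)(C)Oc1ccc(Br)c(O)c1 | intermediate
11 | 3-chloro-3-methylbut-1-yne | C#CC(C)(C)Cl | starting material
12 | 1-bromo-4-(tert-butyldimethylsilyloxy)-2-(2-methylbut-3-yn-2-yloxy)benzene | C#CC(C)(C)Oc1cc(O[Si](C)(C)C(C)(C)C)ccc1Br | intermediate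
13 | bromomagnesium acetylide of 12 | Br[Mg]C#CC(C)(C)Oc1cc(O[Si](C)(C)C(C)(C)C)ccc1Br | intermediate
14 | bis-Grignard reagent (aryl-MgBr and alkynyl-MgBr) from 12 | Br[Mg]C#CC(C)(C)Oc1cc(O[Si](C)(C)C(C)(C)C)ccc1[Mg]Br | intermediate
15 | (R)-1-[4-(tert-butyldimethylsilyloxy)-2-(2-methylbut-3-yn-2-yloxy)phenyl]-3-[3,5-dimethoxy-4-(3-methylbut-2-en-1-yl)phenoxy]propan-2-ol | COc1cc(OC[C@H](O)Cc2ccc(O[Si](C)(C)C(C)(C)C)cc2OC(C)(C)C#C)cc(OC)c1CC=C(C)C | intermediate
16 | (R)-trifluoromethanesulfonate of 15 | COc1cc(OC[C@H](OS(=O)(=O)C(F)(F)F)Cc2ccc(O[Si](C)(C)C(C)(C)C)cc2OC(C)(C)C#C)cc(OC)c1CC=C(C)C | intermediate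
17 | phenonium triflate: spiro[2.5]octadienyl cation from ring B, (R) at the cyclopropane CH that bears the aryloxymethyl group, spiro carbon not defined | COc1cc(OC[C@@H]2CC23C=CC(=[O+][Si](C)(C)C(C)(C)C)C=C3OC(C)(C)C#C)cc(OC)c1CC=C(C)C.[O-]S(=O)(=O)C(F)(F)F | intermediate
18 | (R)-3-[4-(tert-butyldimethylsilyloxy)-2-(2-methylbut-3-yn-2-yloxy)phenyl]-5,7-dimethoxy-6-(3-methylbut-2-en-1-yl)chroman | COc1cc2c(c(OC)c1CC=C(C)C)C[C@H](c1ccc(O[Si](C)(C)C(C)(C)C)cc1OC(C)(C)C#C)CO2 | intermediate
19 | (R)-4'-O-TBS ether of Kanzonol I | COc1cc2c(c(OC)c1CC=C(C)C)C[C@H](c1ccc(O[Si](C)(C)C(C)(C)C)c3c1OC(C)(C)C=C3)CO2 | intermediate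
20 | Kanzonol I, (3R) | COc1cc2c(c(OC)c1CC=C(C)C)C[C@H](c1ccc(O)c3c1OC(C)(C)C=C3)CO2 | target

**Total step count:** 8. **Longest linear sequence:** 6 (steps 1, 2, 3, 6, 7, 8).

**Steps most likely to fail**

**Step 7** is the riskiest.
- Risks: participation by the propargyl ether oxygen (five-ring oxonium, loss of the tertiary group), a hydride shift leading to a 4-arylchroman, five-ring closure at the substituted cyclopropane carbon, or a sluggish gold step next to the silyl ether.
- The fallback sets out from 8 and 14 and comes back at 18. It builds ring C before ring B is attached.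
- Warming 8 in hexafluoroisopropanol lets ring A open the epoxide at its CH2 terminus in a 6-endo Friedel–Crafts cyclisation. This gives (R)-5,7-dimethoxy-6-(3-methylbut-2-en-1-yl)chroman-3-ol F1.
- TsCl in pyridine converts it into (R)-5,7-dimethoxy-6-(3-methylbut-2-en-1-yl)chroman-3-yl 4-methylbenzenesulfonate F2.
- Bis-Grignard reagent 14 displaces the tosylate with inversion under CuI/TMEDA/LiOMe catalysis and gives 18. Ph3PAuNTf2 in CH2Cl2 then closes ring D to 19.

**Step 6** is next.
- Risks: proton transfer from any free alkyne to the aryl Grignard, bromohydrin formation from the epoxide, or copper tied up as acetylide.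
- The fallback sets out from 10 and 8 and comes back at 15. It makes the C–C bond before the alkyne is present.
- n-BuLi (2.1 equiv, Et2O, 0 °C) turns 10 into lithium 2-lithio-5-(tert-butyldimethylsilyloxy)phenoxide F3.
- F3 opens 8 at the CH2 terminus with BF3·OEt2 at −78 °C. This gives (R)-1-[4-(tert-butyldimethylsilyloxy)-2-hydroxyphenyl]-3-[3,5-dimethoxy-4-(3-methylbut-2-en-1-yl)phenoxy]propan-2-ol F4.
- The phenol of F4, far more acidic than the secondary alcohol, is then propargylated selectively with 11 (DBU, CuCl2, MeCN, 0 °C) to give 15.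

**Step 2** is third.
- Risks: hydroboration or isomerisation of the prenyl alkene by pinacolborane and iridium hydrides, or some borylation ortho to methoxy.
- The fallback sets out from 2 and comes back at 6. It has the oxygen in place before the prenyl group arrives.
- Commercial 3,5-dimethoxyphenol F5 is silylated (TIPSCl, imidazole) to (3,5-dimethoxyphenoxy)triisopropylsilane F6.
- n-BuLi lithiates between the two methoxy groups, because the bulky silyl ether neither directs nor admits the base. This gives [2,6-dimethoxy-4-(triisopropylsilyloxy)phenyl]lithium F7.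
- Alkylation with 2 gives [3,5-dimethoxy-4-(3-methylbut-2-en-1-yl)phenoxy]triisopropylsilane F8, and TBAF releases 6.

**Further compounds**
F1 | step 7 | (R)-5,7-dimethoxy-6-(3-methylbut-2-en-1-yl)chroman-3-ol | COc1cc2c(c(OC)c1CC=C(C)C)C[C@@H](O)CO2
F2 | step 7 | (R)-5,7-dimethoxy-6-(3-methylbut-2-en-1-yl)chroman-3-yl 4-methylbenzenesulfonate | COc1cc2c(c(OC)c1CC=C(C)C)C[C@@H](OS(=O)(=O)c1ccc(C)cc1)CO2
F3 | step 6 | lithium 2-lithio-5-(tert-butyldimethylsilyloxy)phenoxide | [Li]Oc1cc(O[Si](C)(C)C(C)(C)C)ccc1[Li]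
F4 | step 6 | (R)-1-[4-(tert-butyldimethylsilyloxy)-2-hydroxyphenyl]-3-[3,5-dimethoxy-4-(3-methylbut-2-en-1-yl)phenoxy]propan-2-ol | COc1cc(OC[C@H](O)Cc2ccc(O[Si](C)(C)C(C)(C)C)cc2O)cc(OC)c1CC=C(C)C
F5 | step 2 | 3,5-dimethoxyphenol | COc1cc(O)cc(OC)c1
F6 | step 2 | (3,5-dimethoxyphenoxy)triisopropylsilane | COc1cc(O[Si](C(C)C)(C(C)C)C(C)C)cc(OC)c1
F7 | step 2 | [2,6-dimethoxy-4-(triisopropylsilyloxy)phenyl]lithium | COc1cc(O[Si](C(C)C)(C(C)C)C(C)C)cc(OC)c1[Li]
F8 | step 2 | [3,5-dimethoxy-4-(3-methylbut-2-en-1-yl)phenoxy]triisopropylsilane | COc1cc(O[Si](C(C)C)(C(C)C)C(C)C)cc(OC)c1CC=C(C)C
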